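**Remarks on numbering and assumptions**

- Locants used throughout: C1 = CH(OBz) next to the quaternary carbon, C2=C3 = alkene, C4 = CH(OBz), C5 = CH(OH), C6 = C(OH)(CH2OH), C7 = the CH2OH carbon; On = oxygen on Cn. "β" is the ring face that carries O6, "α" the face that carries C7. The target is 1β,4β-bis(benzoyloxy), 5α-OH, 6β-OH (1S,4R,5S,6R in these locants).
- The phosphoric acid is defined as the antipode that delivers the enantiomer drawn for 7.
- The acetal carbon of 7 is drawn with isopropyl equatorial (2,4-cis-dioxane); its configuration is immaterial because step 8 removes it.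

## Structural features

The target is a single carbocycle, a cyclohex-2-ene, in which every sp3 ring carbon carries oxygen and C6 also carries the hydroxymethyl carbon C7; the only other rings are the two benzoate phenyls. The four stereocenters C4–C5–C6–C1 are contiguous and end on both sides at the C2=C3 double bond, so both benzoates are allylic. The two benzoates are cis to each other and to the tertiary hydroxyl (all β), whereas O5 is α, trans to both of its neighbours and therefore on the same face as C7. The allylic benzoates are the fragile groups: they can ionise, and under base they can migrate to the free hydroxyls (O1 to the primary O7 is downhill), so the last steps must be non-basic. The real difficulty is the tetrasubstituted carbinol C6 of defined configuration inside a run of four oxygenated stereocenters, together with telling five oxygens apart (two acylated, three free). The feature the key step exploits is a hidden mirror plane: C2 and C3 carry no oxygen, C6 lies para to C3, and C1 and C5 are both oxygenated. With a carbonyl at C3 and C1=C2 and C4=C5 unsaturation the carbocycle is the achiral p-quinol of 4-hydroxybenzyl alcohol, in which C6 is not yet a stereocenter. In that dienone the cis pair O5/C7 is the retron for oxygen delivery from C7 to C5, and the pair C2=C3/O1 is the retron of a Wharton transposition of the remaining enone.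

## Logic of the disconnections

**15 ⇒ 14.** The two O–H bonds at O5 and O7 are replaced by bonds to one acetal carbon (the forward step cuts these two acetal C–O bonds). O5 and O7 are cis-1,3-related and are the two hydroxyls that must stay unacylated besides the tertiary one, so a single tether protects both. The demand is that the acetal is removed under acidic to neutral conditions, where the benzoates do not migrate.

**14 ⇒ 13.** The two ester C–O bonds at O1 and O4 are cut. In 13 these are the only secondary hydroxyls, so no further protection is needed. The forward acylation has to leave the tertiary O6–H alone.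

**13 ⇒ 11 (through 12).** The C2=C3 double bond and the C1–O–H unit are traced back to a C1–C2 oxirane and a C3 ketone (retro-Wharton). This turns the oxygen-free C3 into a carbonyl carbon and restores an enone-derived ring. The demand is a β-oxirane, because the C1–O bond is carried through unchanged.

**11 ⇒ 10.** The two oxirane C–O bonds are cut, leaving the C1=C2–C3=O enone. The forward epoxidation must take the β face; the free O6–H (directing) and the α-fused dioxane (blocking) both point that way.

**10 ⇒ 7.** The C4–O4 bond is cut (and O6 is re-silylated). C4 then becomes the α'-methylene of an enone whose only enolisable position it is. The forward oxidation must place O4 trans to O5 and must not expel O5 by β-elimination.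

**7 ⇒ 4 + 5 (key disconnection).** The C5–O5 bond and the two acetal C–O bonds are cut, which opens the dioxane ring. This removes the stereocenters C5 and C6 (and the acetal carbon) in one stroke and leaves 4, an achiral, planar dienone with two enantiotopic enone arms, plus the simple aldehyde 5. The forward step must choose one of the two arms under catalyst control; the face of attack is fixed by the tether. O6 must be masked so that only the primary hydroxyl engages 5.

**4 ⇒ 2 ⇒ 1.** The O6–Si bond is cut, then the C6–O6 bond (retro-dearomatisation), arriving at a commercial phenol. The forward oxidation must add water at the para carbon, and the later manipulations of 2 must avoid base (loss of formaldehyde with aromatisation).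

## Other disconnections considered

**Alternative 1:** (the first that comes to mind for a cis-ene-1,4-diol) Cut both C1–O and C4–O bonds at once. The forward key step is the [4+2] cycloaddition of singlet oxygen to the trans-dioxygenated diene A1, giving endoperoxide A2, followed by O–O reduction and benzoylation. The chosen plan is preferred on three grounds. A1 is an arene hydrate that aromatises by dehydration under acid. Its two faces differ only by C7 versus H at C6, so facial control depends on protecting groups. The cycloaddition sets only C1 and C4; C5 and C6 must be made enantioselectively beforehand in a separate sequence of about six steps.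

**Alternative 2:** Cut C1–C6 and C4–C5 (Diels–Alder). The forward key step is the cycloaddition of (1E,3E)-1,4-bis(benzoyloxy)buta-1,3-diene A3 with methyl propiolate to give the cis-3,6-bis(benzoyloxy)cyclohexa-1,4-diene ester A4. The cis benzoates would arrive in final form, but A4 is a 1,4-dihydrobenzene with two allylic leaving groups and should lose benzoic acid to an arene at the temperature the deactivated diene needs. There is no handle for absolute control. C5=C6 would still need a face-selective anti-dihydroxylation next to C2=C3.

**Alternative 3:** Cut C2=C3 (ring-closing metathesis). The forward key step closes the octa-1,7-diene A5 with a ruthenium alkylidene. A5 already contains all four stereocenters, so the ring closure solves none of the stereochemical problem. The tetrasubstituted carbinol would have to come from addition to a carbohydrate-derived ketone with uncertain selectivity and a long protecting-group sequence.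

Key step: step 3

## Route

Step 1
Reactants: 1 4-(hydroxymethyl)phenol
Product: 2 4-hydroxy-4-(hydroxymethyl)cyclohexa-2,5-dien-1-one
Conditions: PhI(OAc)2, MeCN/H2O (3:1), 0 °C
Reagents that add atoms: water, O
Why: Oxidative dearomatisation of a para-substituted phenol with a hypervalent iodine reagent: ligand exchange at iodine, then attack of water at the para carbon with loss of iodobenzene gives the p-quinol. The medium stays mildly acidic, so the alkoxide needed for retro-aldol loss of formaldehyde is not formed. No stereocenter arises: 2 has a mirror plane through C3, C6, O6 and C7.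

Step 2
Reactants: 2 4-hydroxy-4-(hydroxymethyl)cyclohexa-2,5-dien-1-one
Product: 4 4-(hydroxymethyl)-4-(triethylsilyloxy)cyclohexa-2,5-dien-1-one, via bis(triethylsilyl) ether 3 (not isolated)
Conditions: Et3SiOTf, 2,6-lutidine, CH2Cl2, −78 to 0 °C; aqueous work-up; crude 3, pyridinium p-toluenesulfonate, MeOH, 0 °C
Reagents that add atoms: triethylsilyl trifluoromethanesulfonate, CC[Si](CC)(CC)OS(=O)(=O)C(F)(F)F
Why: The silyl triflate silylates both hydroxyls, the hindered tertiary one included; acid-catalysed methanolysis then cleaves the far more accessible primary silyl ether (standard primary-over-tertiary selectivity). Acid is chosen because base would allow O-to-O silyl migration and formaldehyde extrusion. The tertiary silyl ether keeps O6 out of the hemiacetal chemistry of step 3.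

Step 3
Reactants: 4 4-(hydroxymethyl)-4-(triethylsilyloxy)cyclohexa-2,5-dien-1-one; 5 2-methylpropanal
Product: 7 (2R,4aR,8aS)-2-isopropyl-4a-(triethylsilyloxy)-4a,8a-dihydro-4H-1,3-benzodioxin-7(8H)-one, via hemiacetal 6 (not isolated)
Conditions: 5 (3 equiv), 3,3'-bis(2,4,6-triisopropylphenyl)-1,1'-binaphthyl-2,2'-diyl hydrogen phosphate (10 mol %, enantiomer chosen for the configuration of 7), CH2Cl2, 0 °C to rt
Reagents that add atoms: none
Why: The primary hydroxyl of 4 adds reversibly to 5 to give hemiacetal 6; the chiral phosphoric acid binds 6 at two points (P=O to the hemiacetal O–H, P–OH to the dienone carbonyl) and the hemiacetal oxygen adds to a β-carbon in an intramolecular oxa-Michael reaction, after which the enol tautomerises. The closest known reaction type is the chiral phosphoric acid catalysed acetalisation/oxa-Michael desymmetrisation of 4-hydroxy- and 4-hydroperoxy-cyclohexadienones, together with the hemiacetal oxa-Michael route from δ-hydroxy enones to 1,3-dioxanes. The 1,3-dioxane closes in a 6-exo-trig mode through a chair-like transition state. C5 is controlled by the tether: an oxygen hanging from C7 can reach only the face of the dienone on which C7 sits, so O5 is necessarily cis to C7 (cis ring fusion). C6 becomes a stereocenter when one of the two enantiotopic enone arms is consumed; the catalyst alone decides which arm reacts, and that choice fixes the absolute configuration of C6 and C5 together. The acetal carbon takes isopropyl equatorial in the chair and is temporary. The step needs enantiotopic-group selectivity (from the catalyst) and chemoselectivity for the primary hydroxyl (secured by the silyl group on O6, which rules out dioxolane or spiro-acetal formation); the absence of base keeps 4 from fragmenting. An achiral planar dienone thus becomes a bicyclic enone that holds the quaternary stereocenter and C5, with C4 and the C1=C2 enone now chemically distinct for the relay.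

Step 4
Reactants: 7 (2R,4aR,8aS)-2-isopropyl-4a-(triethylsilyloxy)-4a,8a-dihydro-4H-1,3-benzodioxin-7(8H)-one
Product: 10 (2R,4aR,8S,8aS)-4a,8-dihydroxy-2-isopropyl-4a,8a-dihydro-4H-1,3-benzodioxin-7(8H)-one, via silyl dienol ether 8 (not isolated), via silyloxy ketone 9 (not isolated)
Conditions: LiN(SiMe3)2, Me3SiCl (internal quench), THF, −78 °C; m-CPBA, NaHCO3, CH2Cl2, −20 °C; HF·pyridine, THF/pyridine, 0 °C to rt
Reagents that add atoms: m-chloroperoxybenzoic acid, OOC(=O)c1cccc(Cl)c1 (oxygen at C4); chlorotrimethylsilane, C[Si](C)(C)Cl (silyl group carried only by 8 and 9)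
Why: Rubottom oxidation: 7 can enolise only toward C4 (C2 is vinylic, C6 quaternary), and the internal quench keeps the enolate short-lived so that β-elimination of O5 should not compete. The peracid attacks the electron-rich silyl enol ether from the β face, anti to the vicinal C5–O bond and to the α-fused dioxane, which places O4 trans to O5. Fluoride then removes both silyl groups and frees the tertiary hydroxyl needed in step 5.

Step 5
Reactants: 10 (2R,4aR,8S,8aS)-4a,8-dihydroxy-2-isopropyl-4a,8a-dihydro-4H-1,3-benzodioxin-7(8H)-one
Product: 11 (2R,4aS,5S,6R,8S,8aS)-5,6-epoxy-4a,8-dihydroxy-2-isopropylhexahydro-4H-1,3-benzodioxin-7(8H)-one (oxirane oxygen β)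
Conditions: t-BuOOH (in decane), 1,8-diazabicyclo[5.4.0]undec-7-ene, CH2Cl2, 0 °C
Reagents that add atoms: tert-butyl hydroperoxide, CC(C)(C)OO
Why: Nucleophilic (Weitz–Scheffer) epoxidation of the enone: the tert-butylperoxide anion adds at C1 and the enolate closes the oxirane with loss of tert-butoxide. The free O6–H hydrogen-bonds to the peroxide anion and delivers it to the β face, while C7 of the cis-fused dioxane shields the α face at C1, so the oxirane oxygen should end syn to O6; this sets C1.

Step 6
Reactants: 11 (2R,4aS,5S,6R,8S,8aS)-5,6-epoxy-4a,8-dihydroxy-2-isopropylhexahydro-4H-1,3-benzodioxin-7(8H)-one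
Product: 13 (2R,4aS,5S,8R,8aS)-2-isopropyl-4a,5,8,8a-tetrahydro-4H-1,3-benzodioxine-4a,5,8-triol, via epoxy hydrazone 12 (not isolated)
Conditions: N2H4·H2O, AcOH (cat.), MeOH, 0 °C to rt
Reagents that add atoms: hydrazine, NN (nitrogen carried only by 12)
Why: Wharton transposition: hydrazone 12 opens the oxirane at C2, the alkenyl diazene loses dinitrogen, and the product carries the C2=C3 double bond and the C1 hydroxyl. The C1–O bond is not touched, so its β configuration is retained, and the former carbonyl carbon C3 becomes the oxygen-free alkene CH of the target. The free C4 hydroxyl is a poor leaving group next to the hydrazone and should stay in place.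

Step 7
Reactants: 13 (2R,4aS,5S,8R,8aS)-2-isopropyl-4a,5,8,8a-tetrahydro-4H-1,3-benzodioxine-4a,5,8-triol
Product: 14 (2R,4aS,5S,8R,8aS)-4a-hydroxy-2-isopropyl-4a,5,8,8a-tetrahydro-4H-1,3-benzodioxine-5,8-diyl dibenzoate
Conditions: BzCl (2.5 equiv), pyridine, CH2Cl2, 0 °C to rt
Reagents that add atoms: benzoyl chloride, O=C(Cl)c1ccccc1
Why: Acylation in pyridine esterifies the two secondary allylic hydroxyls; the tertiary C6 hydroxyl is too hindered to react without a stronger acyl-transfer catalyst, and O5 and O7 are locked in the acetal. No stereocenter is affected.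

Step 8
Reactants: 14 (2R,4aS,5S,8R,8aS)-4a-hydroxy-2-isopropyl-4a,5,8,8a-tetrahydro-4H-1,3-benzodioxine-5,8-diyl dibenzoate
Product: 15 (1R,4S,5R,6S)-5,6-dihydroxy-5-(hydroxymethyl)cyclohex-2-ene-1,4-diyl dibenzoate
Conditions: CF3CO2H/H2O, THF, 0 °C to rt; neutral work-up
Reagents that add atoms: none
Why: Acid-catalysed hydrolysis of the alkylidene acetal releases O5–H and O7–H. Benzoates are stable to aqueous acid at this temperature, and an acidic to neutral medium avoids the base-promoted acyl shifts (O1 to O7, O4 to O5) to which the product is prone.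

## Compound list

1 | 4-(hydroxymethyl)phenol (4-hydroxybenzyl alcohol) | OCc1ccc(O)cc1 | starting material
2 | 4-hydroxy-4-(hydroxymethyl)cyclohexa-2,5-dien-1-one | O=C1C=CC(O)(CO)C=C1 | intermediate
3 | 4-(triethylsilyloxy)-4-[(triethylsilyloxy)methyl]cyclohexa-2,5-dien-1-one | O=C1C=CC(CO[Si](CC)(CC)CC)(O[Si](CC)(CC)CC)C=C1 | intermediate
4 | 4-(hydroxymethyl)-4-(triethylsilyloxy)cyclohexa-2,5-dien-1-one | O=C1C=CC(CO)(O[Si](CC)(CC)CC)C=C1 | intermediate
5 | 2-methylpropanal (isobutyraldehyde) | CC(C)C=O | starting material
6 | 4-[(1-hydroxy-2-methylpropoxy)methyl]-4-(triethylsilyloxy)cyclohexa-2,5-dien-1-one (hemiacetal, both epimers, interconverting) | O=C1C=CC(COC(O)C(C)C)(O[Si](CC)(CC)CC)C=C1 | intermediate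
7 | (2R,4aR,8aS)-2-isopropyl-4a-(triethylsilyloxy)-4a,8a-dihydro-4H-1,3-benzodioxin-7(8H)-one (cis-fused; O5 and C7 α, O6 β) | C1=CC(=O)C[C@H](O2)[C@]1(O[Si](CC)(CC)CC)CO[C@H]2C(C)C | intermediate
8 | (2R,4aR,8aS)-2-isopropyl-4a-(triethylsilyloxy)-7-(trimethylsilyloxy)-4a,8a-dihydro-4H-1,3-benzodioxine | C1=CC(O[Si](C)(C)C)=C[C@H](O2)[C@]1(O[Si](CC)(CC)CC)CO[C@H]2C(C)C | intermediate
9 | (2R,4aR,8S,8aS)-2-isopropyl-4a-(triethylsilyloxy)-8-(trimethylsilyloxy)-4a,8a-dihydro-4H-1,3-benzodioxin-7(8H)-one | C1=CC(=O)[C@@H](O[Si](C)(C)C)[C@H](O2)[C@]1(O[Si](CC)(CC)CC)CO[C@H]2C(C)C | intermediate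
10 | (2R,4aR,8S,8aS)-4a,8-dihydroxy-2-isopropyl-4a,8a-dihydro-4H-1,3-benzodioxin-7(8H)-one (O4 β, trans to O5) | C1=CC(=O)[C@@H](O)[C@H](O2)[C@]1(O)CO[C@H]2C(C)C | intermediate
11 | (2R,4aS,5S,6R,8S,8aS)-5,6-epoxy-4a,8-dihydroxy-2-isopropylhexahydro-4H-1,3-benzodioxin-7(8H)-one (C1–C2 oxirane, oxygen β) | O3[C@H]1[C@@H]3C(=O)[C@@H](O)[C@H](O2)[C@]1(O)CO[C@H]2C(C)C | intermediate
12 | hydrazone of 11 at the ring carbonyl (C3) | O3[C@H]1[C@@H]3C(=NN)[C@@H](O)[C@H](O2)[C@]1(O)CO[C@H]2C(C)C | intermediate
13 | (2R,4aS,5S,8R,8aS)-2-isopropyl-4a,5,8,8a-tetrahydro-4H-1,3-benzodioxine-4a,5,8-triol (O1, O4, O6 all β) | O[C@H]1C=C[C@@H](O)[C@H](O2)[C@]1(O)CO[C@H]2C(C)C | intermediate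
14 | (2R,4aS,5S,8R,8aS)-4a-hydroxy-2-isopropyl-4a,5,8,8a-tetrahydro-4H-1,3-benzodioxine-5,8-diyl dibenzoate | O=C(O[C@H]1C=C[C@@H](OC(=O)c3ccccc3)[C@H](O2)[C@]1(O)CO[C@H]2C(C)C)c1ccccc1 | intermediate
15 | (1R,4S,5R,6S)-5,6-dihydroxy-5-(hydroxymethyl)cyclohex-2-ene-1,4-diyl dibenzoate (IUPAC locants; 1S,4R,5S,6R in the locants of this proposal) | O=C(O[C@H]1C=C[C@@H](OC(=O)c2ccccc2)[C@H](O)[C@]1(O)CO)c1ccccc1 | target

## Step count and least certain steps

Total: 8 steps. Longest linear sequence: 8 steps (1 to 15); 5 and all reagents are used as purchased.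

**Step 3 (key step).** The most likely failure is weak discrimination between the two enantiotopic enone arms, giving low enantiomeric purity. A second is slow cyclisation, because hemiacetal formation at a neopentyl-type primary alcohol is unfavourable, with erosion of the tertiary silyl ether over long reaction times. The fallback changes the oxygen-delivery element and the catalyst class. From 4, phenylboronic acid and the bifunctional amine–thiourea (the N-[3,5-bis(trifluoromethyl)phenyl]thiourea of 9-amino-9-deoxy-epi-quinine or 9-amino-9-deoxy-epi-quinidine, whichever leads to the 4aR,8aS series; boronate hemiester as a chiral hydroxide equivalent, intramolecular B–OH oxa-Michael) should give the cyclic boronate (4aR,8aS)-2-phenyl-4a-(triethylsilyloxy)-4a,8a-dihydro-4H-1,3,2-benzodioxaborinin-7(8H)-one F1. Transesterification with pinacol should release (4R,5S)-5-hydroxy-4-(hydroxymethyl)-4-(triethylsilyloxy)cyclohex-2-en-1-one F2. Acetalisation of F2 with 5 (pyridinium p-toluenesulfonate, MgSO4, CH2Cl2) returns to the route at 7.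

**Step 1.** The most likely failure is oxidation at the benzylic carbinol through a quinone-methide tautomer instead of para-hydroxylation, or loss of formaldehyde from 2 (vinylogous retro-aldol driven by aromatisation) during isolation. The fallback masks the hydroxymethyl group before dearomatisation. From 1, selective silylation of the aliphatic hydroxyl (Et3SiCl, imidazole, CH2Cl2, −20 °C) should give 4-[(triethylsilyloxy)methyl]phenol F3. PhI(OAc)2 in buffered MeCN/H2O should give 4-hydroxy-4-[(triethylsilyloxy)methyl]cyclohexa-2,5-dien-1-one F4. Et3SiOTf/2,6-lutidine then silylates the tertiary hydroxyl and returns to the route at 3 (second operation of step 2).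

**Step 4.** The most likely failure is β-elimination of O5 from the C4 enolate (retro-oxa-Michael, opening the dioxane), or poor facial selectivity in the oxidation of the enol ether. The fallback avoids a free enolate. From 7, α'-acetoxylation with Mn(OAc)3·2H2O in benzene at reflux should give (2R,4aR,8S,8aS)-2-isopropyl-7-oxo-4a-(triethylsilyloxy)-4a,7,8,8a-tetrahydro-4H-1,3-benzodioxin-8-yl acetate F5. HF·pyridine should give the tertiary alcohol (2R,4aR,8S,8aS)-4a-hydroxy-2-isopropyl-7-oxo-4a,7,8,8a-tetrahydro-4H-1,3-benzodioxin-8-yl acetate F6. Methanolysis of the acetate (K2CO3, MeOH, −20 °C) returns to the route at 10.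

**Step 6.** The most likely failure is diversion of the Wharton fragmentation (the alkenyl diazene collapsing by radical pathways, or the α'-hydroxy hydrazone consuming more hydrazine). Material may also be lost in step 5 by base-induced retro-oxa-Michael. The fallback replaces the enone transposition by a cycloaddition and bypasses steps 4 to 6. From 7, KN(SiMe3)2 and N-phenylbis(trifluoromethanesulfonimide) at −78 °C should give the dienyl triflate (2R,4aR,8aS)-2-isopropyl-4a-(triethylsilyloxy)-4a,8a-dihydro-4H-1,3-benzodioxin-7-yl trifluoromethanesulfonate F7. Reduction with Pd(OAc)2, PPh3, HCO2H and Bu3N in DMF should give the diene (2R,4aR,8aS)-2-isopropyl-4a-(triethylsilyloxy)-4a,8a-dihydro-4H-1,3-benzodioxine F8. HF·pyridine should give (2R,4aR,8aS)-2-isopropyl-4a,8a-dihydro-4H-1,3-benzodioxin-4a-ol F9. Photooxygenation (O2, 5,10,15,20-tetraphenylporphyrin, visible light, CH2Cl2, −30 °C) should add singlet oxygen to the β face, anti to the α-fused dioxane, to give the C1,C4-endoperoxide of F9 (peroxide bridge β) F10. Reduction of the O–O bond with thiourea in MeOH returns to the route at 13.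

## Further compounds

F1 | step 3 | (4aR,8aS)-2-phenyl-4a-(triethylsilyloxy)-4a,8a-dihydro-4H-1,3,2-benzodioxaborinin-7(8H)-one | C1=CC(=O)C[C@H](O2)[C@]1(O[Si](CC)(CC)CC)COB2c1ccccc1
F2 | step 3 | (4R,5S)-5-hydroxy-4-(hydroxymethyl)-4-(triethylsilyloxy)cyclohex-2-en-1-one | C1=CC(=O)C[C@H](O)[C@]1(O[Si](CC)(CC)CC)CO
F3 | step 1 | 4-[(triethylsilyloxy)methyl]phenol | Oc1ccc(CO[Si](CC)(CC)CC)cc1
F4 | step 1 | 4-hydroxy-4-[(triethylsilyloxy)methyl]cyclohexa-2,5-dien-1-one | O=C1C=CC(O)(CO[Si](CC)(CC)CC)C=C1
F5 | step 4 | (2R,4aR,8S,8aS)-2-isopropyl-7-oxo-4a-(triethylsilyloxy)-4a,7,8,8a-tetrahydro-4H-1,3-benzodioxin-8-yl acetate | C1=CC(=O)[C@@H](OC(C)=O)[C@H](O2)[C@]1(O[Si](CC)(CC)CC)CO[C@H]2C(C)C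
F6 | step 4 | (2R,4aR,8S,8aS)-4a-hydroxy-2-isopropyl-7-oxo-4a,7,8,8a-tetrahydro-4H-1,3-benzodioxin-8-yl acetate | C1=CC(=O)[C@@H](OC(C)=O)[C@H](O2)[C@]1(O)CO[C@H]2C(C)C
F7 | step 6 | (2R,4aR,8aS)-2-isopropyl-4a-(triethylsilyloxy)-4a,8a-dihydro-4H-1,3-benzodioxin-7-yl trifluoromethanesulfonate | C1=CC(OS(=O)(=O)C(F)(F)F)=C[C@H](O2)[C@]1(O[Si](CC)(CC)CC)CO[C@H]2C(C)C
F8 | step 6 | (2R,4aR,8aS)-2-isopropyl-4a-(triethylsilyloxy)-4a,8a-dihydro-4H-1,3-benzodioxine | C1=CC=C[C@H](O2)[C@]1(O[Si](CC)(CC)CC)CO[C@H]2C(C)C
F9 | step 6 | (2R,4aR,8aS)-2-isopropyl-4a,8a-dihydro-4H-1,3-benzodioxin-4a-ol | C1=CC=C[C@H](O2)[C@]1(O)CO[C@H]2C(C)C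
F10 | step 6 | C1,C4-endoperoxide of F9, peroxide bridge on the β face (cis to the tertiary hydroxyl) | O3[C@H]1C=C[C@@H](O3)[C@H](O2)[C@]1(O)CO[C@H]2C(C)C
A1 | alternative 1 | (1R,2S)-1-(hydroxymethyl)cyclohexa-3,5-diene-1,2-diol (trans-diol; hydroxyls protected as needed) | C1=CC=C[C@H](O)[C@]1(O)CO
A2 | alternative 1 | 8-(hydroxymethyl)-2,3-dioxabicyclo[2.2.2]oct-5-ene-7,8-diol, peroxide bridge cis to the tertiary hydroxyl and trans to the secondary one | O3[C@H]1C=C[C@@H](O3)[C@H](O)[C@]1(O)CO
A3 | alternative 2 | (1E,3E)-buta-1,3-diene-1,4-diyl dibenzoate | O=C(O/C=C/C=C/OC(=O)c1ccccc1)c1ccccc1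
A4 | alternative 2 | methyl cis-3,6-bis(benzoyloxy)cyclohexa-1,4-diene-1-carboxylate (racemic, one enantiomer drawn) | O=C(O[C@H]1C=C[C@@H](OC(=O)c2ccccc2)C=C1C(=O)OC)c1ccccc1
A5 | alternative 3 | (3S,4R,5S,6R)-4,5-dihydroxy-4-(hydroxymethyl)octa-1,7-diene-3,6-diyl dibenzoate (hydroxyls protected as needed) | C=C[C@H](OC(=O)c1ccccc1)[C@@](O)(CO)[C@@H](O)[C@H](OC(=O)c1ccccc1)C=C
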